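Ring C is disconnected at C4–C4a: the pyranone is closed last by intramolecular Friedel–Crafts acylation of ring A. Because C8 already carries the prenyl group, C4a is the only free carbon ortho to O1, so the acyl carbon can reach no other position and the 8-prenyl pattern is fixed without a regiochemical choice. In one operation the step forms the C4–C4a bond, the ketone and ring C, leaving C2 and C3 untouched. Its precursor is the anti (2R,3R) 3-aryloxy-2-hydroxy-3-arylpropanoic acid, assembled by inverting SN2 opening of an enantioenriched trans-glycidate with 2-prenyl-3,5-bis(methoxymethoxy)phenol; ring B carries geranyl and a pivalate.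

Key step: step 12

Assumption: the (R)-configured diarylprolinol silyl ether of step 8 is taken to give the (2R,3S) epoxy aldehyde, as it does with cinnamaldehyde; its mirror image would be used if the sense were opposite.

Naming: geranyl = (2E)-3,7-dimethylocta-2,6-dien-1-yl; prenyl = 3-methylbut-2-en-1-yl; pivalate = 2,2-dimethylpropanoate; flavanone numbering (O1, C2, C3, C4, C4a, C5 to C8, C8a; primed locants for ring B) is used for the chromanones.

Step 1
Reactants: 1 phloroglucinol
Product: 2 3,5-bis(methoxymethoxy)phenol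
Conditions: MOMCl (2.1 equiv), i-Pr2NEt (2.5 equiv), CH2Cl2/DMF, 0 °C → rt
Reagents that add atoms: chloromethyl methyl ether, COCCl
Why: O-Alkylation of the phenoxide with the chloromethyl ether (Williamson-type acetal ether formation) is clean on oxygen, and with two equivalents the bis-ether is the main member of a statistical set that is separable by chromatography, the mono- and tris-ethers being returned or discarded.

Step 2
Reactants: 3 2-methylbut-3-en-2-ol
Product: 4 methyl 2-methylbut-3-en-2-yl carbonate
Conditions: n-BuLi, THF, −78 °C; then ClCO2Me, −78 → 0 °C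
Reagents that add atoms: methyl chloroformate, COC(=O)Cl
Why: Alkoxycarbonylation: the lithium alkoxide of the hindered tertiary allylic alcohol is acylated by the chloroformate to give the carbonate leaving group required for π-allyl palladium chemistry.

Step 3
Reactants: 2 3,5-bis(methoxymethoxy)phenol; 4 methyl 2-methylbut-3-en-2-yl carbonate
Product: 5 1,3-bis(methoxymethoxy)-5-[(2-methylbut-3-en-2-yl)oxy]benzene
Conditions: Pd(PPh3)4 (3 mol%), 4 Å MS, THF, 0 °C → rt
Reagents that add atoms: none
Why: Tsuji–Trost O-allylation: zerovalent palladium ionises the tertiary allylic carbonate with loss of CO2, the methoxide released deprotonates the phenol, and the phenoxide attacks the more substituted terminus of the 1,1-dimethylallyl complex under kinetic control to give the reverse-prenyl aryl ether.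

Step 4
Reactants: 5 1,3-bis(methoxymethoxy)-5-[(2-methylbut-3-en-2-yl)oxy]benzene
Product: 6 3,5-bis(methoxymethoxy)-2-prenylphenol
Conditions: Eu(fod)3 (fod = 6,6,7,7,8,8,8-heptafluoro-2,2-dimethyloctane-3,5-dionate; 10 mol%), CHCl3, 60 °C
Reagents that add atoms: none
Why: Aromatic Claisen rearrangement (a [3,3]-sigmatropic shift, here accelerated by the oxophilic europium complex) delivers the allyl unit with transposition to an ortho carbon and tautomerisation restores the phenol, so the 1,1-dimethylallyl ether becomes the ortho-prenyl phenol, and because the two ortho carbons are equivalent by symmetry only one regioisomer can form.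

Step 5
Reactants: 7 4-hydroxybenzaldehyde; 8 geranyl bromide
Product: 9 3-geranyl-4-hydroxybenzaldehyde
Conditions: KOH (aq., 1 M), rt
Reagents that add atoms: none
Why: Ortho C-alkylation of a phenoxide in water, where hydrogen bonding to oxygen steers the SN2 attack on the primary allylic bromide through carbon with retention of the E alkene; the para position is occupied by the formyl group, so only the ortho carbon can react, and the O-geranyl ether expected as by-product is removed by chromatography.

Step 6
Reactants: 9 3-geranyl-4-hydroxybenzaldehyde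
Product: 10 4-formyl-2-geranylphenyl pivalate
Conditions: PivCl, Et3N, DMAP (cat.), CH2Cl2, 0 °C → rt
Reagents that add atoms: pivaloyl chloride, CC(C)(C)C(=O)Cl
Why: Nucleophile-catalysed (DMAP) acylation of the phenol with the acid chloride gives the hindered aryl ester that makes ring B electron-poor and resists acyl transfer in the later base-mediated steps.

Step 7
Reactants: 10 4-formyl-2-geranylphenyl pivalate
Product: 11 2-geranyl-4-[(1E)-3-oxoprop-1-en-1-yl]phenyl pivalate
Conditions: Ph3P=CHCHO (1.15 equiv), toluene, 80 °C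
Reagents that add atoms: (triphenylphosphoranylidene)acetaldehyde, O=CC=P(c1ccccc1)(c1ccccc1)c1ccccc1
Why: Wittig olefination with the stabilised formylmethylene ylide gives the E enal, the usual outcome for stabilised ylides, and only a small excess of ylide is used so that the product enal is not homologated again.

Step 8
Reactants: 11 2-geranyl-4-[(1E)-3-oxoprop-1-en-1-yl]phenyl pivalate
Product: 12 (2R,3S)-3-[3-geranyl-4-(pivaloyloxy)phenyl]oxirane-2-carbaldehyde
Conditions: (R)-2-{bis[3,5-bis(trifluoromethyl)phenyl](trimethylsilyloxy)methyl}pyrrolidine (10 mol%), 35% aq. H2O2 (1.3 equiv), CH2Cl2, rt; crude product used directly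
Reagents that add atoms: hydrogen peroxide, OO
Why: Aminocatalytic nucleophilic epoxidation (iminium activation, conjugate addition of H2O2, enamine ring closure on the O–O bond): the bulky diaryl(silyloxy)methyl group shields one face of the E iminium ion so that C3 is set as S and the trans ring closure then sets C2 as R, while neutral H2O2 does not touch the isolated trisubstituted alkenes or the aryl ester.

Step 9
Reactants: 12 (2R,3S)-3-[3-geranyl-4-(pivaloyloxy)phenyl]oxirane-2-carbaldehyde
Product: 14 allyl (2R,3S)-3-[3-geranyl-4-(pivaloyloxy)phenyl]oxirane-2-carboxylate, via glycidic acid 13 (not isolated)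
Conditions: NaClO2, NaH2PO4, 2-methylbut-2-ene (excess), t-BuOH/H2O, 0 °C; cold extraction; then KHCO3, allyl bromide, DMF, 0 °C → rt
Reagents that add atoms: sodium chlorite, [Na+].[O-]Cl=O; allyl bromide, C=CCBr
Why: Pinnick oxidation of the aldehyde, with the sacrificial alkene consuming the HOCl that would otherwise attack the geranyl alkenes, followed by SN2 O-alkylation of the carboxylate with allyl bromide; neither operation involves the epoxide carbons, so both stereocentres are retained, and the acid-sensitive glycidic acid is esterified at once.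

Step 10
Reactants: 6 3,5-bis(methoxymethoxy)-2-prenylphenol (1.3 equiv); 14 allyl (2R,3S)-3-[3-geranyl-4-(pivaloyloxy)phenyl]oxirane-2-carboxylate
Product: 15 allyl (2R,3R)-3-[3,5-bis(methoxymethoxy)-2-prenylphenoxy]-3-[3-geranyl-4-(pivaloyloxy)phenyl]-2-hydroxypropanoate
Conditions: Cs2CO3 (20 mol%), DMF, 55 °C
Reagents that add atoms: none
Why: Base-catalysed SN2 opening of the trans epoxide by the caesium phenoxide at the benzylic carbon C3, which is activated by the aryl group whereas attack next to the ester carbonyl is disfavoured, proceeds with inversion (S to R at C3) and leaves C2 untouched, and the electron-poor pivaloyloxy ring suppresses ionisation of the benzylic C–O bond, so the anti (2R,3R) hydroxy ether is expected.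

Step 11
Reactants: 15 allyl (2R,3R)-3-[3,5-bis(methoxymethoxy)-2-prenylphenoxy]-3-[3-geranyl-4-(pivaloyloxy)phenyl]-2-hydroxypropanoate
Product: 16 (2R,3R)-3-[3,5-bis(methoxymethoxy)-2-prenylphenoxy]-3-[3-geranyl-4-(pivaloyloxy)phenyl]-2-hydroxypropanoic acid
Conditions: Pd(PPh3)4 (5 mol%), morpholine (3 equiv), THF, rt; work-up at pH 4
Reagents that add atoms: none
Why: Tsuji–Trost deallylation: zerovalent palladium ionises the allyl ester to a π-allyl complex that morpholine captures, which frees the acid under neutral conditions that spare the aryl pivalate, the acetal ethers, the alkenes and both stereocentres.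

Step 12
Reactants: 16 (2R,3R)-3-[3,5-bis(methoxymethoxy)-2-prenylphenoxy]-3-[3-geranyl-4-(pivaloyloxy)phenyl]-2-hydroxypropanoic acid
Product: 19 (2R,3R)-5,7-bis-O-(methoxymethyl)-4'-O-pivaloyl sanggenol C, via mixed anhydride 17 (not isolated), via chromanone trifluoroacetate 18 (not isolated)
Conditions: (CF3CO)2O (3 equiv), 2,6-di-tert-butyl-4-methylpyridine (4 equiv), CH2Cl2 (0.01 M), −20 → 0 °C; then MeOH, aq. NaHCO3, 0 °C
Reagents that add atoms: none
Why: Intramolecular Friedel–Crafts acylation of a 3-aryloxypropanoic acid (the classical chroman-4-one closure): the anhydride esterifies the C2 hydroxyl, a planned transient protection that stops self-acylation, and turns the carboxyl group into mixed trifluoroacetic anhydride 17, whose acyl carbon is attacked by the trioxygenated ring A, after which the hindered pyridine deprotonates the arenium ion to give 18. Ring C closes in a 6-exo-trig mode at the acyl carbon, the arene π bond lying inside the new ring. No stereocentre is formed: C2 and C3 of the chromanone are C3 and C2 of the acid, carried through unchanged because the medium contains no base able to enolise the new ketone, and the trifluoroacetate on O3 falls off by methanolysis in the hydrogencarbonate work-up. The selectivity required is between the two free carbons of ring A, and the substrate secures it: C4a is ortho to O1 and can reach the acyl carbon through a six-membered transition state, C6 cannot, and the second ortho carbon (C8) is blocked by the prenyl group. High dilution disfavours intermolecular acylation, and scavenging of the acid released protects the acetal ethers, the alkenes and the benzylic C2–O1 bond, which the electron-poor pivaloyloxy ring B further stabilises.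

Step 13
Reactants: 19 (2R,3R)-5,7-bis-O-(methoxymethyl)-4'-O-pivaloyl sanggenol C
Product: 20 4'-O-pivaloyl sanggenol C
Conditions: HCl (1.5 M) in MeOH/THF, 40 °C
Reagents that add atoms: none
Why: Acid-catalysed acetal exchange (solvolysis of the two aryl methoxymethyl ethers in methanol) frees O5 and O7, the ring C stereocentres being stable to acid and the 4'-oxygen staying acylated so that the geranyl group has no neighbouring phenol to cyclise onto.

Step 14
Reactants: 20 4'-O-pivaloyl sanggenol C
Product: 21 sanggenol C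
Conditions: K2CO3 (2 equiv), degassed MeOH, 0 °C, Ar; AcOH quench
Reagents that add atoms: none
Why: Base-mediated transesterification (methanolysis) of the aryl pivalate; at 0 °C under argon and with an acidic quench the 7-phenoxide that forms first disfavours opening of ring C by retro-oxa-Michael or quinone methide pathways, so the (2R,3R) configuration should be kept.

Compound list

1 | phloroglucinol (benzene-1,3,5-triol) | Oc1cc(O)cc(O)c1 | starting material
2 | 3,5-bis(methoxymethoxy)phenol | COCOc1cc(O)cc(OCOC)c1 | intermediate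
3 | 2-methylbut-3-en-2-ol | CC(C)(O)C=C | starting material
4 | methyl 2-methylbut-3-en-2-yl carbonate | COC(=O)OC(C)(C)C=C | intermediate
5 | 1,3-bis(methoxymethoxy)-5-[(2-methylbut-3-en-2-yl)oxy]benzene | COCOc1cc(OCOC)cc(OC(C)(C)C=C)c1 | intermediate
6 | 3,5-bis(methoxymethoxy)-2-(3-methylbut-2-en-1-yl)phenol | COCOc1cc(O)c(CC=C(C)C)c(OCOC)c1 | intermediate
7 | 4-hydroxybenzaldehyde | O=Cc1ccc(O)cc1 | starting material
8 | geranyl bromide, (2E)-1-bromo-3,7-dimethylocta-2,6-diene | CC(C)=CCC/C(C)=C/CBr | starting material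
9 | 3-[(2E)-3,7-dimethylocta-2,6-dien-1-yl]-4-hydroxybenzaldehyde | CC(C)=CCC/C(C)=C/Cc1cc(C=O)ccc1O | intermediate
10 | 4-formyl-2-geranylphenyl 2,2-dimethylpropanoate | CC(C)=CCC/C(C)=C/Cc1cc(C=O)ccc1OC(=O)C(C)(C)C | intermediate
11 | 2-geranyl-4-[(1E)-3-oxoprop-1-en-1-yl]phenyl pivalate | CC(C)=CCC/C(C)=C/Cc1cc(/C=C/C=O)ccc1OC(=O)C(C)(C)C | intermediate
12 | (2R,3S)-3-[3-geranyl-4-(pivaloyloxy)phenyl]oxirane-2-carbaldehyde (trans) | CC(C)=CCC/C(C)=C/Cc1cc([C@@H]2O[C@H]2C=O)ccc1OC(=O)C(C)(C)C | intermediate
13 | (2R,3S)-3-[3-geranyl-4-(pivaloyloxy)phenyl]oxirane-2-carboxylic acid (formed in the flask) | CC(C)=CCC/C(C)=C/Cc1cc([C@@H]2O[C@H]2C(=O)O)ccc1OC(=O)C(C)(C)C | intermediate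
14 | prop-2-en-1-yl (2R,3S)-3-[3-geranyl-4-(pivaloyloxy)phenyl]oxirane-2-carboxylate | CC(C)=CCC/C(C)=C/Cc1cc([C@@H]2O[C@H]2C(=O)OCC=C)ccc1OC(=O)C(C)(C)C | intermediate
15 | prop-2-en-1-yl (2R,3R)-3-[3,5-bis(methoxymethoxy)-2-prenylphenoxy]-3-[3-geranyl-4-(pivaloyloxy)phenyl]-2-hydroxypropanoate (anti) | CC(C)=CCC/C(C)=C/Cc1cc([C@@H](Oc2cc(OCOC)cc(OCOC)c2CC=C(C)C)[C@@H](O)C(=O)OCC=C)ccc1OC(=O)C(C)(C)C | intermediate
16 | (2R,3R)-3-[3,5-bis(methoxymethoxy)-2-prenylphenoxy]-3-[3-geranyl-4-(pivaloyloxy)phenyl]-2-hydroxypropanoic acid (anti) | CC(C)=CCC/C(C)=C/Cc1cc([C@@H](Oc2cc(OCOC)cc(OCOC)c2CC=C(C)C)[C@@H](O)C(=O)O)ccc1OC(=O)C(C)(C)C | intermediate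
17 | (2R,3R)-3-[3,5-bis(methoxymethoxy)-2-prenylphenoxy]-3-[3-geranyl-4-(pivaloyloxy)phenyl]-2-(trifluoroacetoxy)propanoic trifluoroacetic anhydride (formed in the flask) | CC(C)=CCC/C(C)=C/Cc1cc([C@@H](Oc2cc(OCOC)cc(OCOC)c2CC=C(C)C)[C@@H](OC(=O)C(F)(F)F)C(=O)OC(=O)C(F)(F)F)ccc1OC(=O)C(C)(C)C | intermediate
18 | (2R,3R)-5,7-bis-O-(methoxymethyl)-4'-O-pivaloyl-3-O-trifluoroacetyl sanggenol C (formed in the flask) | CC(C)=CCC/C(C)=C/Cc1cc([C@H]2Oc3c(CC=C(C)C)c(OCOC)cc(OCOC)c3C(=O)[C@@H]2OC(=O)C(F)(F)F)ccc1OC(=O)C(C)(C)C | intermediate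
19 | 2-geranyl-4-[(2R,3R)-3-hydroxy-5,7-bis(methoxymethoxy)-4-oxo-8-prenylchroman-2-yl]phenyl pivalate (2,3-trans) | CC(C)=CCC/C(C)=C/Cc1cc([C@H]2Oc3c(CC=C(C)C)c(OCOC)cc(OCOC)c3C(=O)[C@@H]2O)ccc1OC(=O)C(C)(C)C | intermediate
20 | 2-geranyl-4-[(2R,3R)-3,5,7-trihydroxy-4-oxo-8-prenylchroman-2-yl]phenyl pivalate | CC(C)=CCC/C(C)=C/Cc1cc([C@H]2Oc3c(CC=C(C)C)c(O)cc(O)c3C(=O)[C@@H]2O)ccc1OC(=O)C(C)(C)C | intermediate
21 | sanggenol C, (2R,3R)-2-(3-geranyl-4-hydroxyphenyl)-3,5,7-trihydroxy-8-prenylchroman-4-one | CC(C)=CCC/C(C)=C/Cc1cc([C@H]2Oc3c(CC=C(C)C)c(O)cc(O)c3C(=O)[C@@H]2O)ccc1O | target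

Total step count: 14. Longest linear sequence: 10 steps (steps 5 to 14, from 4-hydroxybenzaldehyde).

Steps most likely to fail

1. Step 12 (ring closure). The closure may stall or go astray in three ways: acid-induced loss of the acetal ethers followed by O-acylation that deactivates ring A, trifluoroacetylation of ring A by the reagent itself, or slow attack because the neighbouring trifluoroacetoxy group lowers the reactivity of the anhydride. The fallback sets out from 15 and comes back at 20. The acid is closed as a preformed acyl chloride that carries a lasting silyl ether on O2, so that neither an anhydride reagent nor free acid is present. Silylation of 15 (Et3SiCl, imidazole, DMF, 0 °C → rt) gives the allyl 2-(triethylsilyloxy) ester F1. Deallylation under the conditions of step 11 gives the 2-(triethylsilyloxy) acid F2. 1-Chloro-N,N,2-trimethylprop-1-en-1-amine (CH2Cl2, 0 °C) converts it under neutral conditions into the acyl chloride F3. AgOSO2CF3 with 2,6-di-tert-butyl-4-methylpyridine (CH2Cl2, −40 → 0 °C) then closes ring C by Friedel–Crafts acylation to the 3-O-triethylsilyl chromanone F4. The conditions of step 13 remove the silyl ether together with both acetals and return the route to 20.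

2. Step 10 (epoxide opening). The opening may lose stereochemical fidelity through partial ionisation of the benzylic C–O bond, may be diverted by attack of the ambident phenoxide through carbon or by pivaloyl transfer from ring B to the phenoxide, or may simply be slow with the hindered nucleophile. The fallback sets out from 12 (with phenol 6) and comes back at 16, bypassing steps 9 to 11. Reduction of 12 (NaBH4, MeOH, −20 °C) gives the epoxy alcohol F5. Opening by phenol 6 mediated by Ti(O-i-Pr)4 (toluene, 50 °C), in which the titanium-bound hydroxymethyl group directs the phenoxide to C3 with inversion, gives the 1,2-diol F6. Oxidation of the primary alcohol alone (TEMPO cat., NaOCl cat., NaClO2, MeCN/phosphate buffer pH 6.7, rt) gives acid 16 with the same (2R,3R) configuration.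

3. Step 14 (pivalate cleavage). Once the 4'-phenoxide exists, ring C may open by a retro-oxa-Michael or quinone methide pathway and reclose with epimerisation at C2, C3 may epimerise by enolisation, and traces of air may oxidise the product to the flavonol. The fallback sets out from 16 and comes back at 21. The pivalate is removed before ring C exists, so that no dihydroflavonol meets anything more basic than hydrogencarbonate. Hydrazinolysis of 16 (N2H4·H2O, THF/MeOH, Ar, 0 °C → rt; a weakly basic nucleophile that leaves the phenol un-ionised) gives the phenol acid F7. The protocol of step 12 with one more equivalent of (CF3CO)2O also masks the phenol, passing through the tris(trifluoroacetyl) anhydride F8 and the chromanone bis(trifluoroacetate) F9. Its methanolic NaHCO3 work-up delivers 5,7-bis-O-(methoxymethyl) sanggenol C F10. The conditions of step 13, applied for the shortest time that completes the reaction, then give 21.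

Further compounds

F1 | step 12 | prop-2-en-1-yl (2R,3R)-3-[3,5-bis(methoxymethoxy)-2-prenylphenoxy]-3-[3-geranyl-4-(pivaloyloxy)phenyl]-2-(triethylsilyloxy)propanoate | CC(C)=CCC/C(C)=C/Cc1cc([C@@H](Oc2cc(OCOC)cc(OCOC)c2CC=C(C)C)[C@@H](O[Si](CC)(CC)CC)C(=O)OCC=C)ccc1OC(=O)C(C)(C)C
F2 | step 12 | (2R,3R)-3-[3,5-bis(methoxymethoxy)-2-prenylphenoxy]-3-[3-geranyl-4-(pivaloyloxy)phenyl]-2-(triethylsilyloxy)propanoic acid | CC(C)=CCC/C(C)=C/Cc1cc([C@@H](Oc2cc(OCOC)cc(OCOC)c2CC=C(C)C)[C@@H](O[Si](CC)(CC)CC)C(=O)O)ccc1OC(=O)C(C)(C)C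
F3 | step 12 | (2R,3R)-3-[3,5-bis(methoxymethoxy)-2-prenylphenoxy]-3-[3-geranyl-4-(pivaloyloxy)phenyl]-2-(triethylsilyloxy)propanoyl chloride | CC(C)=CCC/C(C)=C/Cc1cc([C@@H](Oc2cc(OCOC)cc(OCOC)c2CC=C(C)C)[C@@H](O[Si](CC)(CC)CC)C(=O)Cl)ccc1OC(=O)C(C)(C)C
F4 | step 12 | (2R,3R)-5,7-bis-O-(methoxymethyl)-4'-O-pivaloyl-3-O-triethylsilyl sanggenol C | CC(C)=CCC/C(C)=C/Cc1cc([C@H]2Oc3c(CC=C(C)C)c(OCOC)cc(OCOC)c3C(=O)[C@@H]2O[Si](CC)(CC)CC)ccc1OC(=O)C(C)(C)C
F5 | step 10 | 2-geranyl-4-[(2S,3S)-3-(hydroxymethyl)oxiran-2-yl]phenyl pivalate | CC(C)=CCC/C(C)=C/Cc1cc([C@@H]2O[C@H]2CO)ccc1OC(=O)C(C)(C)C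
F6 | step 10 | 4-{(1R,2S)-1-[3,5-bis(methoxymethoxy)-2-prenylphenoxy]-2,3-dihydroxypropyl}-2-geranylphenyl pivalate | CC(C)=CCC/C(C)=C/Cc1cc([C@@H](Oc2cc(OCOC)cc(OCOC)c2CC=C(C)C)[C@@H](O)CO)ccc1OC(=O)C(C)(C)C
F7 | step 14 | (2R,3R)-3-[3,5-bis(methoxymethoxy)-2-prenylphenoxy]-3-(3-geranyl-4-hydroxyphenyl)-2-hydroxypropanoic acid | CC(C)=CCC/C(C)=C/Cc1cc([C@@H](Oc2cc(OCOC)cc(OCOC)c2CC=C(C)C)[C@@H](O)C(=O)O)ccc1O
F8 | step 14 | (2R,3R)-3-[3,5-bis(methoxymethoxy)-2-prenylphenoxy]-3-[3-geranyl-4-(trifluoroacetoxy)phenyl]-2-(trifluoroacetoxy)propanoic trifluoroacetic anhydride | CC(C)=CCC/C(C)=C/Cc1cc([C@@H](Oc2cc(OCOC)cc(OCOC)c2CC=C(C)C)[C@@H](OC(=O)C(F)(F)F)C(=O)OC(=O)C(F)(F)F)ccc1OC(=O)C(F)(F)F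
F9 | step 14 | (2R,3R)-5,7-bis-O-(methoxymethyl)-3,4'-bis-O-trifluoroacetyl sanggenol C | CC(C)=CCC/C(C)=C/Cc1cc([C@H]2Oc3c(CC=C(C)C)c(OCOC)cc(OCOC)c3C(=O)[C@@H]2OC(=O)C(F)(F)F)ccc1OC(=O)C(F)(F)F
F10 | step 14 | (2R,3R)-5,7-bis-O-(methoxymethyl) sanggenol C | CC(C)=CCC/C(C)=C/Cc1cc([C@H]2Oc3c(CC=C(C)C)c(OCOC)cc(OCOC)c3C(=O)[C@@H]2O)ccc1O
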